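(The runs come from a simulation for substances that don't exist; noise was put on by code.)

You asked for a quick number, with the hunch that the new flask's charge of starting material would shift the ratio. We start from the easy step and divide.

the same everywhere: first nucleophile 12.5 mM

| charge | starting material | second nucleophile | protic impurity | remark | time |
|---|---|---|---|---|---|
| beta | 3.4 mM | 2.5 mM | 1 mM | run made earlier |  |
| gamma | 7.5 mM | 2.5 mM | 1 mM | run made earlier |  |
| flask | 5.0 mM | 2.50 mM | 1.00 mM |  | 4.0 min |

| run | time / min | target / % | other capture product / % |
|---|---|---|---|
| beta | 0.200 | 1.2 | 3.1 |
| beta | 0.417 | 1.4 | 5.4 |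
| beta | 1.00 | 2.5 | 7.3 |
| beta | 2.50 | 3.8 | 9.6 |
| gamma | 0.333 | 2.0 | 4.6 |
| gamma | 0.833 | 2.8 | 6.5 |
| gamma | 1.50 | 3.1 | 8.0 |
| gamma | 2.50 | 3.3 | 8.5 |

(each reading ± 0.3 percentage points)



1. ratio of target to other capture product at 2.0 s
2. ratio of target to other capture product at 4.0 min

1. At the last reading, 2.50 min, the ratio of target to other capture product is 0.396 in beta and 0.388 in gamma, although gamma was charged with about twice the starting material. With a scatter of 0.3 percentage points per reading, we see no shift with that charge.

2. We read this as one intermediate captured by both nucleophiles, each capture proportional to intermediate times nucleophile. The intermediate then cancels from the ratio, and the nucleophile concentrations remain.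

3. Pooling those last readings gives a ratio of 0.392. Dividing by the charge ratio of first to second nucleophile gives 0.0785: target per other capture product at equal nucleophile concentrations, the selectivity factor.

4. For the new flask, we multiply by its charges, 12.5 mM over 2.50 mM, and get 0.392. We commit to this for both times: by its last reading gamma's other capture product had taken a quarter of the second nucleophile charge, and its ratio still reads as above.

The forecast gives 0.4 at 2.0 s and 0.38 at 4.0 min, on the ground that “the ratio depends mainly on the nucleophile concentrations”, against our 0.392 for both.

The new flask gives 0.382 at 2.0 s and 0.394 at 4.0 min.

    starting material → intermediate (k = 0.0700 /s)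
    first nucleophile + intermediate → target (k = 1600 /M/s)
    second nucleophile + intermediate → other capture product (k = 21000 /M/s)
    intermediate → solvolysis product (k = 430 /s)
    starting material ⇌ dormant form (K = 2.00, k = 0.120 /s)
    first nucleophile + protic impurity → quenched reagent (k = 10.0 /M/s)

At 4.00 min the new flask holds solvolysis product amounting to 85.8% of the starting material charged, against 3.73% as target and 9.45% as other capture product. With 7.5 mM of first nucleophile and the rest of the recipe unchanged, the selectivity factor 0.0785 gives 0.235, and that neighbour flask stands at 0.230 at 4.0 min.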